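The six-membered quinone ring (C1 and C4 carbonyls, C2 and C5 hydroxylated, C3 methyl, C6 pentadecyl) is a tautomer of a cyclohexane-1,2,4,5-tetraone. It is therefore a head-to-tail cyclic dimer of two three-carbon 2-oxoacyl units, C1–C2–C3 and C4–C5–C6. Disconnecting C3–C4 and C6–C1 gives two 2-oxo esters, ethyl 2-oxobutanoate and ethyl 2-oxooctadecanoate. Their crossed double Claisen condensation (intermolecular Claisen, then Dieckmann closure) forms both acyl–α-carbon bonds, the ring and the final oxidation level in one operation, without redox steps or protecting groups. The long-chain keto ester comes from hexadecylmagnesium bromide and diethyl oxalate.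

Key step: step 2

Remark: the target has no stereocentre; its SMILES shows one of two equivalent enol tautomers of the same 2,5-dihydroxy-1,4-benzoquinone.

Step 1
Reactants: 1 1-bromohexadecane; 2 diethyl oxalate
Product: 4 ethyl 2-oxooctadecanoate, via hexadecylmagnesium bromide 3 (not isolated)
Conditions: Mg turnings, I2 (cat.), THF, reflux; then added to 2 (3 equiv), THF/Et2O, −78 °C; aq. HCl quench at −78 °C
Reagents that add atoms: none
Why: Grignard acylation of a dialkyl oxalate, in which the tetrahedral magnesium alkoxide of mono-addition persists at −78 °C until the quench, so inverse addition into excess oxalate should stop at the 2-oxo ester.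

Step 2
Reactants: 4 ethyl 2-oxooctadecanoate; 5 ethyl 2-oxobutanoate
Product: 8 2,5-dihydroxy-3-methyl-6-pentadecyl-1,4-benzoquinone, via open-chain trioxo ester 6 (not isolated), via disodium quinonediolate 7 (not isolated)
Conditions: 4 premixed with 5 (4 equiv), added to NaOEt (alcohol-free, 5.5 equiv), Et2O, 0 °C to rt, Ar; then 2 M HCl
Reagents that add atoms: none
Why: Ethoxide reversibly forms the C3 enolates of both 2-oxo esters; the enolate of 5 attacks the ester carbonyl of 4 (Claisen) to give the open-chain trioxo ester 6 as its stabilised enolate, and a second enolisation at the long-chain CH2 closes the ring by attack on the remaining ester carbonyl (the opposite order of the two acylations converges on the same ring), so that the C3–C4 and C6–C1 bonds of the quinone arise in one flask. The closest known reaction type is the base-mediated self-condensation of 2-oxo esters to 3,6-dialkyl-2,5-dihydroxy-1,4-benzoquinones, a Claisen–Dieckmann sequence run here in its crossed form. The six-membered ring closes in the 6-(enolendo)-exo-trig mode. No stereocentre is formed; the cyclohexane-1,2,4,5-tetraone tautomerises to the dihydroxyquinone, and its disodium salt 7 is the thermodynamic sink that should pull the reversible aldol and Claisen equilibria forward before acid releases 8. The head-to-tail, para-dialkyl constitution is secured by the substrates, since each 2-oxo ester has one enolisable CH2 and one acyl leaving group; crossed versus homo condensation is not secured by structure and is biased by the fourfold excess of cheap 5, while the homo-condensation quinones (3,6-dimethyl and 3,6-dipentadecyl) should differ enough in polarity and solubility to be removed by extraction and crystallisation.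

Compound list
1 | 1-bromohexadecane | CCCCCCCCCCCCCCCCBr | starting material
2 | diethyl oxalate | CCOC(=O)C(=O)OCC | starting material
3 | hexadecylmagnesium bromide | CCCCCCCCCCCCCCCC[Mg]Br | intermediate
4 | ethyl 2-oxooctadecanoate | CCCCCCCCCCCCCCCCC(=O)C(=O)OCC | intermediate
5 | ethyl 2-oxobutanoate | CCC(=O)C(=O)OCC | starting material
6 | ethyl 3-methyl-2,4,5-trioxohenicosanoate | CCCCCCCCCCCCCCCCC(=O)C(=O)C(C)C(=O)C(=O)OCC | intermediate
7 | disodium 3-methyl-6-pentadecyl-1,4-benzoquinone-2,5-diolate | CCCCCCCCCCCCCCCC1=C([O-])C(=O)C(C)=C([O-])C1=O.[Na+].[Na+] | intermediate
8 | 2,5-dihydroxy-3-methyl-6-pentadecyl-1,4-benzoquinone (2,5-dihydroxy-3-methyl-6-pentadecylcyclohexa-2,5-diene-1,4-dione) | CCCCCCCCCCCCCCCC1=C(O)C(=O)C(C)=C(O)C1=O | target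

Total step count: 2
Longest linear sequence: 2 steps (1 → 4 → 8)

Steps most likely to fail (the route has only two steps, so both are ranked):

1. Step 2. The keto ester enolates may be diverted into aldol addition at the ketone carbonyl followed by lactonisation, and the long-chain partner may be lost to statistical homo-condensation, so that little material passes through the crossed Claisen pathway. The fallback sets out from 1 and comes back to the route at 8. It closes the ring by a [4+2] double oxalate Claisen in which only the four-carbon partner can enolise, so no statistical pairing arises. Compound 1 would alkylate but-1-ynyllithium (but-1-yne, n-BuLi, THF/DMPU, −78 °C to rt) to give icos-3-yne F1. Oxidation of the triple bond (RuCl3 cat., NaIO4, CCl4/MeCN/H2O, rt) should give icosane-3,4-dione F2. Slow addition of F2 to excess diethyl oxalate 2 and NaOEt in Et2O/EtOH, then 2 M HCl, should close the ring through the disodium salt 7 and deliver 8.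

2. Step 1. The tetrahedral intermediate may collapse before the quench, which would lead to double addition of the Grignard reagent, and Wurtz coupling may consume the bromide during magnesium insertion. The fallback sets out from 1 and comes back to the route at 4. It replaces acylation of an organometallic by alkylation of an acyl-anion equivalent. The sodium salt of ethyl 1,3-dithiane-2-carboxylate (NaH, DMF/toluene, 0 °C to rt) would be alkylated by 1 to ethyl 2-hexadecyl-1,3-dithiane-2-carboxylate F3. Oxidative dethioketalisation (PhI(OCOCF3)2, MeCN/H2O, rt) should then release 4.

Further compounds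
F1 | step 2 | icos-3-yne | CCC#CCCCCCCCCCCCCCCCC
F2 | step 2 | icosane-3,4-dione | CCC(=O)C(=O)CCCCCCCCCCCCCCCC
F3 | step 1 | ethyl 2-hexadecyl-1,3-dithiane-2-carboxylate | CCCCCCCCCCCCCCCCC1(SCCCS1)C(=O)OCC
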